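All runs are simulated for substances that don't exist.

Coupling partner is the concentration I follow here, since the two earlier runs differ in nothing else.

| flask | substrate | coupling partner | remark | time |
|---|---|---|---|---|
| midnight | 0.020 M (in portions, 2) | 0.040 M | run made earlier; portions every 80 min |  |
| winter | 0.020 M (in portions, 2) | 0.16 M | run made earlier; portions every 80 min |  |
| flask | 0.020 M (in portions, 2) | 0.0800 M | the portions of substrate follow each other after 80 min, the first at the start | 8.0 h |

| run | time / h | target / % | intermediate C / % |
|---|---|---|---|
| midnight | 0.500 | 0 | 0.9 |
| midnight | 1.50 | 0.1 | 0.3 |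
| midnight | 3.00 | 0.2 | 0.5 |
| midnight | 4.00 | 0.4 | 1.0 |
| midnight | 6.00 | 0.3 | 1.7 |
| midnight | 8.00 | 0 | 2.9 |
| winter | 0.667 | 0 | 0.5 |
| winter | 1.00 | 0 | 0 |
| winter | 2.00 | 0 | 0.8 |
| winter | 3.00 | 0 | 2.7 |
| winter | 5.00 | 1.6 | 11.0 |
| winter | 8.00 | 2.5 | 26.8 |

(readings scatter by 0.5 percentage points)

- how much target the flask holds at 8.0 h, in percent of the substrate charged
- how much intermediate C the flask holds at 8.0 h, in percent of the substrate charged
- how much intermediate B the flask holds at 8.0 h, in percent of the substrate charged
- how much intermediate A the flask holds at 8.0 h, in percent of the substrate charged



A bench rule says that a reagent charged well above the other stays near its charge and acts as a constant, the pseudo-first-order case. With substrate, portions and time held, I then expect intermediate C to go with a power of the partner. The last readings, 2.9% at 0.040 M of partner and 26.8% at 0.16 M, give 1.60: the logarithm of the ratio of the C readings over the logarithm of the ratio of the partner charges, which I call the apparent order. It is a reading, and the scatter of 0.5 percentage points on the midnight value alone moves it by about 0.124. Taken from the midnight reading to this flask's 0.0800 M, it gives 8.82% of intermediate C at 8.0 h. Neither intermediate A nor intermediate B is read in either run, so I commit to no figure for them.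

The rule has borders. Counted one for one, the substrate charge equals a quarter of this flask's partner charge and half of the midnight run's. I also expect a power to bend once the material feeding intermediate C thins, and the last winter reading already stands at a quarter of the charge as intermediate C. So I trust the order between the two runs and not above the winter charge.

The forecast, which reads “an apparent order of about 1.5” from the two runs, gives target 0.7%, intermediate C 8.5%, intermediate B 25% and intermediate A 42%. Its C is lower than mine.

This flask gives target 1.10%, intermediate C 9.81%, intermediate B 30.6% and intermediate A 53.8%.

    coupling partner + intermediate E → target (k = 3.50 M⁻¹ h⁻¹)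
    substrate → intermediate A (k = 0.501 h⁻¹)
    intermediate B → intermediate E (k = 0.0232 h⁻¹)
    coupling partner + intermediate A → intermediate B (k = 1.49 M⁻¹ h⁻¹)
    intermediate C ⇌ intermediate D (K = 2.20, k = 0.0156 h⁻¹)
    coupling partner + intermediate B → intermediate C (k = 1.19 M⁻¹ h⁻¹)

At 8.00 h this flask keeps 86% of its partner's charge. Its intermediate C stands 0.99 points above my figure. Carried by the order 1.60 from this flask's intermediate C to the neighbour charged with 0.20 M of partner, the power promises 42.7%, but that neighbour holds less, 35.4%.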